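**Retrosynthetic overview**
1. Flavanone 11 ⇒ open-chain (9S)-hydroxy-triketo tert-butyl ester 7. In one pot ring C closes first (O1–C8a, cyclodehydration), then ring A (C4a–C5, acylketene closure and aromatisation).
2. 7 ⇒ trianion of diketo ester 5 + ethyl (S)-3-hydroxy-3-phenylpropanoate 6 (C4–C4a bond). The stereocentre is bought in with 6 and no bond to it is made or broken afterwards.
3. 5 ⇒ dianion of 3 + Weinreb acetamide 4 (C8–C8a bond); 3 ⇒ tert-butyl acetoacetate 1 + geranyl bromide 2.
4. Ring order: B is purchased (phenyl of 6); C then A, both in step 4. Geranyl is fixed at C6 because it sits on the α-carbon of the β-keto ester, between the future C5 and C7.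

Assumption: 6 is bought as the single (S) enantiomer; enolates and polyanions made in situ count as activated forms of the numbered compound and are not numbered; chain carbons are labelled with the flavanone numbering they end up with (O1, C2 … C8a).

**Route**

Step 1
Reactants: 1 tert-butyl acetoacetate; 2 geranyl bromide
Product: 3 tert-butyl (4E)-2-acetyl-5,9-dimethyldeca-4,8-dienoate (tert-butyl 2-geranylacetoacetate, racemic at C2)
Conditions: NaH (1.0 equiv), 1 (1.3 equiv), THF, 0 °C; then 2 (1.0 equiv), 0 → 23 °C
Reagents that add atoms: none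
Why: Acetoacetic ester C-alkylation (SN2 of the sodium enolate on a primary allylic bromide, E-alkene untouched); excess 1 suppresses dialkylation, and the racemic C2 centre disappears on aromatisation.

Step 2
Reactants: 3 tert-butyl 2-geranylacetoacetate; 4 N-methoxy-N-methylacetamide
Product: 5 tert-butyl 2-[(2E)-3,7-dimethylocta-2,6-dien-1-yl]-3,5-dioxohexanoate (racemic at C2, enol mixture)
Conditions: LDA (2.2 equiv), THF, −78 → 0 °C; then 4 (1.05 equiv), −78 → −20 °C; AcOH quench
Reagents that add atoms: none
Why: Huckin–Weiler dianion γ-acylation; the Weinreb amide gives a chelated tetrahedral adduct that releases the 1,3-diketone only on quench, so the product cannot protonate unreacted dianion or be attacked twice.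

Step 3
Reactants: 5 tert-butyl 2-geranyl-3,5-dioxohexanoate; 6 ethyl (3S)-3-hydroxy-3-phenylpropanoate
Product: 7 tert-butyl (9S)-2-[(2E)-3,7-dimethylocta-2,6-dien-1-yl]-9-hydroxy-3,5,7-trioxo-9-phenylnonanoate (C2 epimers, keto–enol mixture, used after cold work-up)
Conditions: 5 (2.2 equiv), LDA (6.7 equiv), THF, −78 → −20 °C; then lithium alkoxide of 6 (6 + LDA 1.0 equiv, −78 °C), −40 → 0 °C; AcOH, −78 °C
Reagents that add atoms: none
Why: Crossed Claisen condensation of a β,δ-diketo ester trianion at its terminal carbon (biomimetic polyketide chain extension) with an ester whose β-hydroxyl is masked as the lithium alkoxide; the C9 stereocentre comes from 6 unchanged.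

Step 4
Reactants: 7 tert-butyl (9S)-2-geranyl-9-hydroxy-3,5,7-trioxo-9-phenylnonanoate
Product: 11 (2S)-6-geranylpinocembrin (target), via dihydropyranone keto ester 8 (not isolated), via acylketene 9 (not isolated), via cyclohexadienone 10 (not isolated)
Conditions: CSA (5 mol %), 4 Å MS, xylenes (0.02 M), 23 °C, 1 h; then 2,6-lutidine (10 mol %), 140 °C, 3 h
Reagents that add atoms: none
Why: Proposed new method: the C9 hydroxyl adds 6-exo to the δ-carbonyl and the hemiketal dehydrates to the 2,3-dihydro-4H-pyran-4-one 8 (ring C; the C–O bond at the stereocentre is never broken, so (S) is retained), then on heating the tert-butyl β-keto ester loses tert-butanol to acylketene 9, whose dienol tautomer is a dienylketene that closes by 6π-electrocyclisation (C-acylation at C4a) to dienone 10 and enolises to the phenol (ring A), the competing O-acylation to a 2-pyrone being blocked because the C8a oxygen is already the ring ether; closest known reaction types are thermolysis of tert-butyl acetoacetates or dioxinones to acylketenes, the electrocyclisation–aromatisation end of the Danheiser benzannulation, and biomimetic polyketide aromatisation.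

**Compound list**
1 | tert-butyl acetoacetate | CC(=O)CC(=O)OC(C)(C)C | starting material
2 | geranyl bromide, (2E)-1-bromo-3,7-dimethylocta-2,6-diene | CC(C)=CCC/C(C)=C/CBr | starting material
3 | tert-butyl (4E)-2-acetyl-5,9-dimethyldeca-4,8-dienoate (racemic) | CC(C)=CCC/C(C)=C/CC(C(C)=O)C(=O)OC(C)(C)C | intermediate
4 | N-methoxy-N-methylacetamide | CC(=O)N(C)OC | starting material
5 | tert-butyl 2-[(2E)-3,7-dimethylocta-2,6-dien-1-yl]-3,5-dioxohexanoate (racemic) | CC(C)=CCC/C(C)=C/CC(C(=O)CC(C)=O)C(=O)OC(C)(C)C | intermediate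
6 | ethyl (3S)-3-hydroxy-3-phenylpropanoate | CCOC(=O)C[C@H](O)c1ccccc1 | starting material
7 | tert-butyl (9S)-2-[(2E)-3,7-dimethylocta-2,6-dien-1-yl]-9-hydroxy-3,5,7-trioxo-9-phenylnonanoate (C2 epimers) | CC(C)=CCC/C(C)=C/CC(C(=O)CC(=O)CC(=O)C[C@H](O)c1ccccc1)C(=O)OC(C)(C)C | intermediate
8 | tert-butyl 2-[(2E)-3,7-dimethylocta-2,6-dien-1-yl]-3-oxo-4-[(2S)-4-oxo-2-phenyl-3,4-dihydro-2H-pyran-6-yl]butanoate | CC(C)=CCC/C(C)=C/CC(C(=O)CC1=CC(=O)C[C@@H](c2ccccc2)O1)C(=O)OC(C)(C)C | intermediate
9 | (2S)-6-[(5E)-6,10-dimethyl-2-oxo-3-(oxomethylidene)undeca-5,9-dien-1-yl]-2-phenyl-2,3-dihydro-4H-pyran-4-one (acylketene) | CC(C)=CCC/C(C)=C/CC(=C=O)C(=O)CC1=CC(=O)C[C@@H](c2ccccc2)O1 | intermediate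
10 | (2S)-6-[(2E)-3,7-dimethylocta-2,6-dien-1-yl]-7-hydroxy-2-phenyl-2,3-dihydro-4H-chromene-4,5(4aH)-dione (C4a epimers) | CC(C)=CCC/C(C)=C/CC1=C(O)C=C2O[C@H](c3ccccc3)CC(=O)C2C1=O | intermediate
11 | (2S)-6-[(2E)-3,7-dimethylocta-2,6-dien-1-yl]-5,7-dihydroxy-2-phenyl-2,3-dihydro-4H-chromen-4-one (6-geranylpinocembrin, CNP0201748.1) | CC(C)=CCC/C(C)=C/Cc1c(O)cc2c(c1O)C(=O)C[C@@H](c1ccccc1)O2 | target

**Totals**
Total steps: 4. Longest linear sequence: 4 (1/2 → 3 → 5 → 7 → 11).

**Steps most likely to fail, with fallbacks**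

Step 4 is the main risk. The open 1,3,5-triketone could close to a γ-pyrone or the benzylic alcohol could dehydrate before ring C forms. Residual water would hydrolyse the ketene and lead to decarboxylation, and hot acid could cyclise the ortho-geranyl phenol to a chroman (hence the sieves and the lutidine buffer). The fallback sets out from 7 and comes back at 11. Ring C is closed alone (CSA, 4 Å MS, CH2Cl2, 23 °C) and dihydropyranone keto ester 8 is isolated. Ring A is then closed anionically instead of through the ketene: KOtBu (2.5 equiv), THF, −40 → 0 °C, a Dieckmann-type C-acylation of the extended enolate at C4a by the tert-butyl ester followed by aromatisation, with a cold AcOH quench. The ee must be checked by chiral HPLC because the phenoxide can open reversibly to the chalcone. This fallback makes no compound outside the list (F0).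

Step 3 is the second risk. The lithium alkoxide of 6 is a sluggish acyl donor, may be deprotonated at its α-carbon, and needs excess trianion. The fallback sets out from 6 and comes back at 7. Aminolysis of 6 (MeNHOMe·HCl, iPrMgCl, THF, −20 °C) gives (3S)-3-hydroxy-N-methoxy-N-methyl-3-phenylpropanamide F1. Silylation (TBSCl, imidazole, DMF) gives (3S)-3-[(tert-butyldimethylsilyl)oxy]-N-methoxy-N-methyl-3-phenylpropanamide F2. The trianion of 5 (1.2 equiv, LDA, THF, −78 → −20 °C) adds once to F2 to give tert-butyl (9S)-9-[(tert-butyldimethylsilyl)oxy]-2-geranyl-3,5,7-trioxo-9-phenylnonanoate F3. HF·pyridine (THF, 0 °C) removes the silyl group and returns 7.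

Step 2 is the third risk. The dianion of an α-substituted acetoacetate may O-acylate or enolise the acetamide. The fallback sets out from 3 and comes back at 5. It swaps acylation for aldol addition then oxidation: the dianion of 3 (LDA, THF, −78 °C) adds to acetaldehyde to give tert-butyl 2-geranyl-5-hydroxy-3-oxohexanoate F4, and Dess–Martin periodinane (CH2Cl2, 23 °C) oxidises F4 to 5.

**Further compounds**
F0 | step 4 | none | none
F1 | step 3 | (3S)-3-hydroxy-N-methoxy-N-methyl-3-phenylpropanamide | CON(C)C(=O)C[C@H](O)c1ccccc1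
F2 | step 3 | (3S)-3-[(tert-butyldimethylsilyl)oxy]-N-methoxy-N-methyl-3-phenylpropanamide | CON(C)C(=O)C[C@H](O[Si](C)(C)C(C)(C)C)c1ccccc1
F3 | step 3 | tert-butyl (9S)-9-[(tert-butyldimethylsilyl)oxy]-2-[(2E)-3,7-dimethylocta-2,6-dien-1-yl]-3,5,7-trioxo-9-phenylnonanoate | CC(C)=CCC/C(C)=C/CC(C(=O)CC(=O)CC(=O)C[C@H](O[Si](C)(C)C(C)(C)C)c1ccccc1)C(=O)OC(C)(C)C
F4 | step 2 | tert-butyl 2-[(2E)-3,7-dimethylocta-2,6-dien-1-yl]-5-hydroxy-3-oxohexanoate | CC(C)=CCC/C(C)=C/CC(C(=O)CC(C)O)C(=O)OC(C)(C)C
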